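The amounts to follow are fractions of the charge of Z, and I call x the fraction of charged Z still there, which starts at one.

    Z → G (k1 = 0.0711 /min)
    Z → E (k2 = 0.153 /min)
    2 Z → Z2 (k3 = 0.233 /M/min)

Z 2.0 M; time 1.0 h

- in percentages every species weighs as the Z in it: one Z2 counts as two
- a step written with two of one species runs at k times the square of its concentration and takes two of it each time
- the reaction counts as stopped when no species that holds the Z changes by six tenths of a point or more over the second half of the time
- run time (flask): 1.0 h

* at 1.0 h, what has stopped the reaction, if anything has (all of Z has reacted / it is still moving / forward and back rates have come level)
* amount of G at 1.0 h, in percent of the Z charged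
* amount of E at 1.0 h, in percent of the Z charged

1. The two one-Z steps, to G and to E, together take Z at 0.224 /min, and I write B, the pairing ratio, for the rate of loss of Z through the step to Z2 over the rate through the one-Z steps at the start: 4.16.

2. The ratio at any moment is B times x, so the one-Z steps take a share of one over one plus Bx, which at the start is 19.4%, and pairing leads there.

3. That share rises as x falls, so I first take it at x of 0.5, which gives 32.5%; G gets 31.7% of that, or about 10.3% of the charge.

4. The one-Z steps alone bring x down to 0.120% by half the time, less than 0.5 of a point and inside the stopping mark, so I commit to all of Z having reacted.

5. Step 3 is the weak link, since one share stands in for a changing one. Averaging over x from one to nothing gives the logarithm of one plus B, divided by B: this is F, the one-Z share, the part of the charge that leaves through the steps to G and to E by the time Z is used up, an overall selectivity 39.5%. So G is 12.5% and E is 27.0%.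

The forecast says all of Z has reacted, with G at 12.5% and E at 26.9%, on the grounds that “Z is consumed, and the steps are irreversible”.

The flask gives all of Z has reacted, with 0% of Z left, G at 12.5% and E at 26.9%.

In the flask as charged, half of the turnover to Z2 is done by 0.533 min, earlier than the 1.63 min for G, and G already reads 8.47% at 0.0500 h. For the forecast's G to be wrong by 5 points, the charge of Z would have to go down to 0.950 M or up to 4.90 M, with the time and all else held, for there the computed answer for G has moved that far.

For a neighbour flask with 1.2 M of Z, B is 2.50 and F is 50.2%, which gives G 15.9% and E 34.3%. The computed neighbour flask stands at G 15.9% and E 34.2%.

(The numbers were chosen freely; the result is computed.)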